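## Retrosynthetic overview

1. The aryl ether is made last by Mitsunobu coupling of umbelliferone with primary alcohol 11, followed by ester hydrolysis.
2. C3‑Me and C4‑CH2O both come from the ring ketone of 6: methylation, enol triflate, Pd formylation to tetrasubstituted enal 9, then Cu–H conjugate reduction (sets C3) and base equilibration (sets C4).
3. Key strategy, chosen instead of cuprate addition/enolate alkylation on a cyclopentenone: the propanoate and isobutenyl arms are the two ends of a sacrificial cyclohexenone. Reductive silylation of (R)‑Hajos–Parrish ketone and ozonolytic unzipping of its C4–C5 bond give the cis quaternary/tertiary pair directly; a Wittig reaction caps the aldehyde.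
4. Ring order: no ring is built. The cyclopentane is the five‑membered ring of 1 throughout, the six‑membered ring is destroyed in step 2, and the coumarin is purchased.

Assumption: (R)‑(–)‑Hajos–Parrish ketone is treated as a catalogue compound (otherwise two known steps from 2‑methylcyclopentane‑1,3‑dione, methyl vinyl ketone and D‑proline).

## Route

**Step 1**
Reactants: 1, (R)‑Hajos–Parrish ketone
Product: 2, (3aS,7aR)‑5‑[dimethyl(phenyl)silyl]oxy‑7a‑methyl‑2,3,3a,6,7,7a‑hexahydro‑1H‑inden‑1‑one (cis‑fused; 3a‑H syn to 7a‑CH3)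
Conditions: [(Ph3P)CuH]6 (5 mol %), PhMe2SiH (1.3 equiv), PhMe, rt
Reagents that add atoms: dimethylphenylsilane, C[SiH](C)c1ccccc1
Why: Stryker‑type Cu–H conjugate reduction with silane turnover reduces only the enone and silylates the copper enolate, so the enol ether is regiospecifically C4=C5; hydride is delivered to C3a syn to the angular methyl (same sense as H2/Pd on this enone), giving the cis‑hydrindane in which C4 and C7 (future isobutenyl and propanoate carbons) are cis.

**Step 2**
Reactants: 2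
Product: 3, 3‑[(1R,2R)‑2‑formyl‑1‑methyl‑5‑oxocyclopentyl]propanoic acid (formyl cis to the propanoic acid arm)
Conditions: O3, CH2Cl2, –78 °C; PPh3, –78 °C → rt; pH 5 aqueous work‑up
Reagents that add atoms: ozone, [O-][O+]=O
Why: Ozonolysis of the silyl enol ether (the only C=C present) cleaves C4–C5 to a silyl ester (acid on work‑up) and an aldehyde; no stereocentre is formed and the neutral reductive work‑up avoids epimerising the aldehyde α‑carbon.

**Step 3**
Reactants: 3
Product: 4, methyl 3‑[(1R,2R)‑2‑formyl‑1‑methyl‑5‑oxocyclopentyl]propanoate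
Conditions: TMSCHN2, PhMe/MeOH (4:1), 0 °C
Reagents that add atoms: trimethylsilyldiazomethane, C[Si](C)(C)C=[N+]=[N-]
Why: Diazoalkane esterification is neutral, so the acid is masked for the ylide, enolate and Mitsunobu steps without touching the aldehyde α‑stereocentre.

**Step 4**
Reactants: 4; 5, isopropyltriphenylphosphonium iodide
Product: 6, methyl 3‑[(1R,2S)‑1‑methyl‑2‑(2‑methylprop‑1‑en‑1‑yl)‑5‑oxocyclopentyl]propanoate (isobutenyl cis to the propanoate arm; descriptor changes, geometry retained)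
Conditions: 5, KHMDS, THF, 0 °C; then 4, –78 → 0 °C
Reagents that add atoms: 5, CC(C)[P+](c1ccccc1)(c1ccccc1)c1ccccc1.[I-] (delivers C(CH3)2)
Why: Wittig olefination with the non‑stabilised isopropylidene ylide is selective for the aldehyde over the hindered neopentyl ketone and the ester; fast addition at low temperature preserves the α‑stereocentre.

**Step 5**
Reactants: 6
Product: 7, methyl 3‑[(1R,2S,4RS)‑1,4‑dimethyl‑2‑(2‑methylprop‑1‑en‑1‑yl)‑5‑oxocyclopentyl]propanoate (epimers at the new methyl carbon)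
Conditions: LiHMDS, THF, –78 °C; MeI, –78 → –30 °C
Reagents that add atoms: iodomethane, CI
Why: Ketone enolate alkylation; only one α‑position can enolise (the other is quaternary) and LiHMDS deprotonates the ketone rather than the ester; the new centre's configuration is irrelevant because it becomes sp2 in step 6.

**Step 6**
Reactants: 7
Product: 8, methyl 3‑[(1R,5S)‑1,3‑dimethyl‑5‑(2‑methylprop‑1‑en‑1‑yl)‑2‑(trifluoromethylsulfonyloxy)cyclopent‑2‑en‑1‑yl]propanoate
Conditions: KHMDS, THF, –78 °C; PhNTf2, –78 → 0 °C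
Reagents that add atoms: N‑phenyl‑bis(trifluoromethanesulfonimide), FC(F)(F)S(=O)(=O)N(c1ccccc1)S(=O)(=O)C(F)(F)F
Why: Enol triflate formation by O‑sulfonylation of the only possible ketone enolate, as for steroidal 17‑ketones flanked by a quaternary carbon.

**Step 7**
Reactants: 8
Product: 9, methyl 3‑[(1R,5S)‑2‑formyl‑1,3‑dimethyl‑5‑(2‑methylprop‑1‑en‑1‑yl)cyclopent‑2‑en‑1‑yl]propanoate
Conditions: Pd(PPh3)4 (5 mol %), LiCl, CO (1 atm), Bu3SnH (slow addition), THF, 50 °C
Reagents that add atoms: carbon monoxide, [C-]#[O+]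
Why: Pd‑catalysed reductive carbonylation (Stille formylation) of the vinyl triflate installs the future CH2O carbon as an enal; the ester and the isolated trisubstituted olefin are inert.

**Step 8**
Reactants: 9
Product: 10, methyl 3‑[(1R,2R,3S,5S)‑2‑formyl‑1,3‑dimethyl‑5‑(2‑methylprop‑1‑en‑1‑yl)cyclopentyl]propanoate
Conditions: [(Ph3P)CuH]6 (0.4 equiv), PhH/THF, H2O (2 equiv), rt; then DBU, CH2Cl2, rt
Reagents that add atoms: none
Why: Stryker conjugate reduction delivers hydride to C3 from the face of the C5 methyl, opposite the pseudoaxial propanoate arm and the isobutenyl group, so the C3 methyl ends cis to the isobutenyl; DBU then equilibrates the aldehyde‑bearing C4 to the thermodynamic isomer (trans to C3‑Me, cis to the quaternary methyl).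

**Step 9**
Reactants: 10
Product: 11, methyl 3‑[(1R,2R,3S,5S)‑2‑(hydroxymethyl)‑1,3‑dimethyl‑5‑(2‑methylprop‑1‑en‑1‑yl)cyclopentyl]propanoate
Conditions: NaBH4, MeOH, –20 °C
Reagents that add atoms: none
Why: Chemoselective borohydride reduction of the aldehyde in the presence of the methyl ester; reduction fixes the C4 configuration.

**Step 10**
Reactants: 11; 12, umbelliferone (7‑hydroxycoumarin)
Product: 13, methyl 3‑[(1R,2R,3S,5S)‑1,3‑dimethyl‑5‑(2‑methylprop‑1‑en‑1‑yl)‑2‑{[(2‑oxo‑2H‑chromen‑7‑yl)oxy]methyl}cyclopentyl]propanoate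
Conditions: PPh3, DIAD, THF, 0 °C → rt
Reagents that add atoms: 12, O=c1ccc2ccc(O)cc2o1
Why: Mitsunobu etherification of the primary alcohol with the acidic phenol (pKa about 7.8); the reaction is at CH2, so no stereocentre is affected.

**Step 11**
Reactants: 13
Product: 14, ferulsinaic acid, 3‑[(1R,2R,3S,5S)‑1,3‑dimethyl‑5‑(2‑methylprop‑1‑en‑1‑yl)‑2‑{[(2‑oxo‑2H‑chromen‑7‑yl)oxy]methyl}cyclopentyl]propanoic acid
Conditions: LiOH, THF/H2O, rt; then 1 M HCl to pH 2
Reagents that add atoms: lithium hydroxide/water, [Li+].[OH-]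
Why: Saponification of the methyl ester; any coumarin lactone opened by hydroxide recloses spontaneously on acidification, and no stereocentre is epimerisable.

## Compound list

1 | (R)‑(–)‑Hajos–Parrish ketone, (7aR)‑7a‑methyl‑2,3,7,7a‑tetrahydro‑1H‑indene‑1,5(6H)‑dione | C[C@@]12CCC(=O)C=C1CCC2=O | starting material
2 | (3aS,7aR)‑5‑[dimethyl(phenyl)silyl]oxy‑7a‑methyl‑2,3,3a,6,7,7a‑hexahydro‑1H‑inden‑1‑one | C[Si](C)(c1ccccc1)OC1=C[C@@H]2CCC(=O)[C@]2(C)CC1 | intermediate
3 | 3‑[(1R,2R)‑2‑formyl‑1‑methyl‑5‑oxocyclopentyl]propanoic acid | O=C[C@@H]1CCC(=O)[C@]1(C)CCC(=O)O | intermediate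
4 | methyl 3‑[(1R,2R)‑2‑formyl‑1‑methyl‑5‑oxocyclopentyl]propanoate | O=C[C@@H]1CCC(=O)[C@]1(C)CCC(=O)OC | intermediate
5 | isopropyltriphenylphosphonium iodide | CC(C)[P+](c1ccccc1)(c1ccccc1)c1ccccc1.[I-] | starting material
6 | methyl 3‑[(1R,2S)‑1‑methyl‑2‑(2‑methylprop‑1‑en‑1‑yl)‑5‑oxocyclopentyl]propanoate | CC(C)=C[C@@H]1CCC(=O)[C@]1(C)CCC(=O)OC | intermediate
7 | methyl 3‑[(1R,2S,4RS)‑1,4‑dimethyl‑2‑(2‑methylprop‑1‑en‑1‑yl)‑5‑oxocyclopentyl]propanoate | CC(C)=C[C@@H]1CC(C)C(=O)[C@]1(C)CCC(=O)OC | intermediate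
8 | methyl 3‑[(1R,5S)‑1,3‑dimethyl‑5‑(2‑methylprop‑1‑en‑1‑yl)‑2‑(trifluoromethylsulfonyloxy)cyclopent‑2‑en‑1‑yl]propanoate | CC(C)=C[C@@H]1CC(C)=C(OS(=O)(=O)C(F)(F)F)[C@]1(C)CCC(=O)OC | intermediate
9 | methyl 3‑[(1R,5S)‑2‑formyl‑1,3‑dimethyl‑5‑(2‑methylprop‑1‑en‑1‑yl)cyclopent‑2‑en‑1‑yl]propanoate | CC(C)=C[C@@H]1CC(C)=C(C=O)[C@]1(C)CCC(=O)OC | intermediate
10 | methyl 3‑[(1R,2R,3S,5S)‑2‑formyl‑1,3‑dimethyl‑5‑(2‑methylprop‑1‑en‑1‑yl)cyclopentyl]propanoate | CC(C)=C[C@@H]1C[C@H](C)[C@@H](C=O)[C@]1(C)CCC(=O)OC | intermediate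
11 | methyl 3‑[(1R,2R,3S,5S)‑2‑(hydroxymethyl)‑1,3‑dimethyl‑5‑(2‑methylprop‑1‑en‑1‑yl)cyclopentyl]propanoate | CC(C)=C[C@@H]1C[C@H](C)[C@@H](CO)[C@]1(C)CCC(=O)OC | intermediate
12 | umbelliferone (7‑hydroxy‑2H‑chromen‑2‑one) | O=c1ccc2ccc(O)cc2o1 | starting material
13 | methyl 3‑[(1R,2R,3S,5S)‑1,3‑dimethyl‑5‑(2‑methylprop‑1‑en‑1‑yl)‑2‑{[(2‑oxo‑2H‑chromen‑7‑yl)oxy]methyl}cyclopentyl]propanoate | CC(C)=C[C@@H]1C[C@H](C)[C@@H](COc2ccc3ccc(=O)oc3c2)[C@]1(C)CCC(=O)OC | intermediate
14 | ferulsinaic acid | CC(C)=C[C@@H]1C[C@H](C)[C@@H](COc2ccc3ccc(=O)oc3c2)[C@]1(C)CCC(=O)O | target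

## Summary

Total steps: 11. Longest linear sequence: 11 (from 1).

Steps most likely to fail:

1. **Step 8.** The tetrasubstituted enal may react slowly with Cu–H, and the C3 facial selectivity rests on monocyclic conformational bias only. Fallback: postpone the Wittig by carrying the step‑3 aldehyde as its dimethyl acetal, saturate the enal C=C by heterogeneous hydrogenation (Pd/C, syn addition anti to the propanoate arm), equilibrate C4 as before, and install the isobutenyl group afterwards.
2. **Step 4.** The ylide may enolise the hindered α‑stereogenic aldehyde instead of adding, eroding the cis C1/C5 relationship. Fallback: non‑basic two‑stage olefination, using aldehyde‑selective Takai methylenation (CH2I2/Zn/Ti(OiPr)4) followed by cross‑metathesis with 2‑methyl‑2‑butene (Grubbs II).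
3. **Step 1.** The key step needs both cis ring fusion and a regiodefined enol ether from a hindered β,β‑disubstituted enone. Fallback: separate the two tasks. Hydrogenate 1 (H2, Pd/C) to the cis‑diketone, then form the cyclohexanone silyl enol ether under thermodynamic conditions (toward the ring‑fusion CH, as in 5β‑3‑keto steroids) before the same ozonolysis.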